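The data were computed from invented constants, and the scatter is random.

0.0578 min⁻¹ is what this flask has to average. I call it the mean pace: minus the logarithm of the unreacted part of the electrophile, divided by the time. It is a mean pseudo-first-order rate constant.

all flasks: electrophile 0.011 M

| charge | free base | protonated nucleophile | scavenger | remark | time |
|---|---|---|---|---|---|
| green | 0.0083 M | 0.011 M | 3.3 mM | run made earlier |  |
| teal | 0.019 M | 0.011 M | 3.3 mM | run made earlier |  |
| flask |  | 0.0110 M | 3.30 mM |  | 12 min |

- green (time / min: product / %): 0.667: 8; 2.00: 14; 3.00: 21; 5.00: 27; 8.00: 30; 10.0: 32
- teal (time / min: product / %): 0.667: 9; 2.00: 22; 3.00: 31; 5.00: 40; 8.00: 52; 10.0: 61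

(scatter of a reading: 1.5 percentage points)

- the concentration of free base at which the part of the electrophile that has reacted at 12 min is just 50 %, in M

- the amount of free base is what is sought; it is there from the start

Which numbers must I know well? Electrophile, protonated nucleophile and scavenger are charged in the flask as in both runs, so my reckoning between the runs holds them fixed. Free base matters: at 10.0 min, green with 0.0083 M reads 32 %, and teal with 0.019 M reads 61 %. Time matters too, since the readings stop before 12 min. Over its last interval green gains 2 percentage points, teal 9 points.

So I go round twice, assuming a straight line in free base. The last readings give paces of 0.0386 min⁻¹ for green and 0.0942 min⁻¹ for teal, and the line reaches the wanted pace at 12.0 mM. Then I repeat each run's last gain up to 12 min. That estimates 34.0 % for green and 70.0 % for teal, and the line now gives 12.1 mM.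

The forecast says 0.011 M, lower than my figure, and of its last step it says “the slow scavenging trims this”.

The flask gives 0.0124 M, so the forecast held within its margin.

    electrophile + nucleophile → acid set free + product (k = 0.257 M⁻¹ s⁻¹)
    nucleophile + acid set free ⇌ protonated nucleophile, settled at all times (K = 1.77 × 10⁵ M⁻¹)
    acid set free + free base ⇌ salt of the base, settled at all times (K = 2.72 × 10⁶ M⁻¹)
    nucleophile + acid set free ⇌ idle adduct, settled at all times (K = 27.0 M⁻¹)
    acid set free + scavenger → scavenged by-product (k = 10.9 M⁻¹ s⁻¹)

In this flask the electrophile's half-life by its step with the nucleophile is 8.2 min at 2.61 min and 34 min at 12.0 min, so its momentary pace by this step falls from 0.0846 min⁻¹, above the mean pace of 0.0578 min⁻¹, to 0.0207 min⁻¹, below it. With a fifth less free base, 42.1 % of the electrophile in this flask has reacted at 12 min, a mean pace of 0.0456 min⁻¹, which is less than 0.0578 min⁻¹.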